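Start with a count of coupling partner, taking 3 of them for each substrate that ends as tris adduct.

| flask | substrate | coupling partner | remark | time |
|---|---|---|---|---|
| Tuesday's | 0.40 M | 0.28 M | run made earlier |  |
| Thursday's | 0.40 M | 0.67 M | run made earlier |  |
| Saturday's | 0.40 M | 1.8 M | run made earlier |  |
| noon | 0.40 M | 1.60 M |  | 2.0 h |
| summer | 0.40 M | 0.320 M |  | 2.0 h |
| autumn | 0.40 M | 1.00 M |  | 2.0 h |

- Tuesday's (time / min: tris adduct / %, substrate / %): 12.0: 1.0, 87.3; 25.0: 1.8, 74.8; 40.0: 1.5, 69.0; 50.0: 2.8, 64.0; 60.0: 2.4, 64.5
- Thursday's (time / min: tris adduct / %, substrate / %): 5.00: 0.8, 85.7; 15.0: 3.6, 64.6; 30.0: 12.9, 47.5; 40.0: 20.2, 42.4; 60.0: 23.8, 37.8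
- Saturday's (time / min: tris adduct / %, substrate / %): 12.0: 19.4, 38.3; 25.0: 53.4, 15.9; 40.0: 72.9, 7.8; 50.0: 80.2, 4.7; 60.0: 86.8, 5.4

(readings scatter by 1 percentage point)

- which of these holds the largest part of the substrate at the end of noon (first product / bis adduct / tris adduct / substrate)
- which of these holds the largest part of the substrate at the end of summer (first product / bis adduct / tris adduct / substrate)
- which of these holds the largest part of the substrate at the end of autumn (first product / bis adduct / tris adduct / substrate)
- how much tris adduct is there at the end of noon, in percent of the substrate charged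



Work out the margin of noon, 0.400 M: the coupling partner charged minus 3 times the substrate charged. With a positive margin, take substrate as the limiting reagent. Count each substrate lost as tris adduct at once, which leaves first product and bis adduct out of the balance; then [coupling partner] is the margin plus 3[substrate], and the rate k[substrate][coupling partner] integrates in closed form. The fraction of substrate left is the margin divided by the charged [coupling partner] times exp(margin·k·t), minus 3 times the charged [substrate]. Read an effective k from Saturday's reading at 40.0 min: 0.0666 L mol⁻¹ min⁻¹. For tris adduct, use the fraction s of substrate left: tris = 1 − s(1 + ln(1/s)). At that reading this gives 72.3%, and Saturday's run shows 72.9%.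

Now take two ways to noon. The first holds partner at the margin as a pseudo-first-order shortcut, so s = exp(−margin·k·t), and tris comes to 82.8%. The second uses the closed form: s is 1.06% and tris is 94.1%, higher. Test both on Saturday's run at 50.0 min. The shortcut gives 13.6% substrate, the closed form 4.98%, and the reading is 4.7%. So the shortcut cheats, and I commit to 94.1%. For summer the closed form gives substrate 73.4% and tris adduct 3.92%, with substrate ahead. For autumn it gives substrate 20.0% and tris adduct 47.7%, with tris adduct ahead. Trust these two figures less, since both margins are negative, −0.880 M and −0.200 M. Tuesday's run, with a negative margin too, reads 64.5% substrate at 60.0 min, below the 76.7% that the count of 3 allows.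

The forecast names tris adduct, substrate and tris adduct for noon, summer and autumn, with 94% of tris adduct at noon (range 90% to 97%), “integrating with the falling partner”.

At the end of noon tris adduct holds 95.2%, against 2.59% of bis adduct. At the end of summer substrate holds 54.6%, against 21.3% of first product. At the end of autumn tris adduct holds 62.1%, against 17.1% of bis adduct.

    crystals ⇌ by-product, rate k1*(cs1 - [by-product]) while solid is left; crystals form when [by-product] > cs1 (solubility = 0.170 M, k = 0.00470 s⁻¹)
    substrate + coupling partner → first product + by-product (k = 8.90 × 10⁻⁴ L mol⁻¹ s⁻¹)
    coupling partner + first product → bis adduct + by-product (k = 0.00230 L mol⁻¹ s⁻¹)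
    coupling partner + bis adduct → tris adduct + by-product (k = 0.00160 L mol⁻¹ s⁻¹)

The margin of noon leaves a quarter of the partner charged, 25.0%, and the noon flask holds 27.1% at 2.00 h and 25.0% at 20.0 h. Now take the neighbouring flask with 1.0 M of substrate. Its margin is −1.40 M, negative, so coupling partner becomes the limiting reagent, and its charge covers tris adduct up to 53.3%. At 2.00 h that flask has 0.0564% of its partner left, with substrate at 28.6%, bis adduct at 23.2% and tris adduct at 32.6%.

(The data are simulated for an exercise; noise was put on by code.)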